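**Plan**
- Numbering: ring A is numbered as the phenol (C1 OH, C2 O-aryl, Br on C3, C4 and C6); ring B is the 2-bromophenyl ring.
- Retrosynthetic cuts, in order: the C4–Br bond (para to the free hydroxyl), the diaryl ether bond from the C2 oxygen to ring B, the two O–CH3 bonds, and last the C3–Br and C6–Br bonds.
- Enabling feature: the bromines on C3 and C6 sit directly beside the oxygens on C2 and C1, so ring A hides a mirror-symmetric 3,6-dibromocatechol whose two oxygens are equivalent until one is arylated.
- Forward: veratrole is doubly ortho-lithiated and brominated, demethylated, mono-arylated on either oxygen with a 2-bromophenyl iodonium salt made from 1-bromo-2-iodobenzene, and brominated once at C4.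
- No ring is formed, since both benzene rings are bought. The target has no stereocentre, so all control is regiochemical: oxygen-directed lithiation, symmetry, and para direction by the free hydroxyl.

Key step: step 1

**Step 1**
Reactants: 1 1,2-dimethoxybenzene (veratrole)
Product: 3 1,4-dibromo-2,3-dimethoxybenzene, via 3,6-dilithio-1,2-dimethoxybenzene 2 (not isolated)
Conditions: n-BuLi (3 equiv), TMEDA (3 equiv), hexane, 0 °C → rt, 24 h; suspension of 2 then transferred into BrCCl2CCl2Br (3.5 equiv), THF, –78 °C → rt
Reagents that add atoms: 1,2-dibromo-1,1,2,2-tetrachloroethane, BrC(Cl)(Cl)C(Cl)(Cl)Br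
Why: Directed ortho-metalation: each methoxy oxygen binds the TMEDA-solvated butyllithium and delivers the base to its only free neighbouring C–H, so the first lithium enters at C3 and the second, directed by the other methoxy group, at C6 rather than at C4 or C5, which have no coordinating neighbour. The dilithio species 2 is then brominated at both carbanionic carbons by halophilic attack on BrCCl2CCl2Br, the resulting beta-bromo carbanion collapsing to tetrachloroethene and LiBr, so that the C3–Br and C6–Br bonds form in one flask. The closest known reaction type is the double ortho-lithiation of 1,2-dimethoxybenzene followed by quench with silyl or halogen electrophiles. No ring is closed and no stereocentre is created. The selectivity needed is 3,6- over 3,4-, 3,5- or 4,5-substitution, the opposite of what electrophilic bromination of a catechol ether gives, and it is secured by the two oxygen directing groups; adding 2 to an excess of the bromine donor at –78 °C keeps aryllithium away from aryl bromide and so should suppress lithium–bromine exchange scrambling.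

**Step 2**
Reactants: 3 1,4-dibromo-2,3-dimethoxybenzene
Product: 5 3,6-dibromobenzene-1,2-diol, via cyclic bromoborane ester 4 (not isolated)
Conditions: BBr3 (2.2 equiv), CH2Cl2, –78 °C → rt; then H2O, 0 °C
Reagents that add atoms: none
Why: Lewis-acid ether cleavage (BBr3 demethylation), in which boron binds each methoxy oxygen, bromide removes the methyl group by SN2 as bromomethane and the cyclic aryl borate 4 is hydrolysed on work-up, while the aryl C–Br bonds are inert to BBr3.

**Step 3**
Reactants: 6 1-bromo-2-iodobenzene; 7 1,3,5-trimethoxybenzene
Product: 9 (2-bromophenyl)(2,4,6-trimethoxyphenyl)iodonium 4-methylbenzenesulfonate, via hydroxy(tosyloxy)iodoarene 8 (not isolated)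
Conditions: mCPBA (1.1 equiv), TsOH·H2O (1.1 equiv), MeCN, 77 °C, 30 min; then 7 (1.1 equiv), 77 °C, 10 min; precipitation with Et2O
Reagents that add atoms: 4-methylbenzenesulfonic acid monohydrate, Cc1ccc(cc1)S(=O)(=O)O.O
Why: One-pot diaryliodonium salt synthesis, in which mCPBA oxidises the aryl iodide to trivalent iodine, TsOH traps it as the Koser-type reagent 8, and electrophilic aromatic substitution on the very electron-rich arene 7 gives the unsymmetrical salt whose trimethoxyphenyl group serves as a non-transferred dummy ligand.

**Step 4**
Reactants: 5 3,6-dibromobenzene-1,2-diol; 9 (2-bromophenyl)(2,4,6-trimethoxyphenyl)iodonium 4-methylbenzenesulfonate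
Product: 10 3,6-dibromo-2-(2-bromophenoxy)phenol
Conditions: 5 (1.5 equiv), K2CO3 (1.0 equiv), 9 (1.0 equiv), degassed MeCN, argon, rt → 50 °C; dilute HCl work-up, chromatography (excess 5 recovered)
Reagents that add atoms: none
Why: Metal-free O-arylation of a phenoxide with a diaryliodonium salt (ligand exchange at trivalent iodine, then ligand coupling), in which the mono-phenoxide of the symmetric diol 5 attacks iodine and the electron-poorer 2-bromophenyl group is transferred in preference to the trimethoxyphenyl group, either oxygen giving the same ether, while excess diol, one equivalent of base and the crowding of the remaining hydroxyl between Br and O-aryl should hold the reaction at mono-arylation without touching any C–Br bond.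

**Step 5**
Reactants: 10 3,6-dibromo-2-(2-bromophenoxy)phenol
Product: 11 3,4,6-tribromo-2-(2-bromophenoxy)phenol
Conditions: Br2 (1.05 equiv), AcOH, rt, dark; aq Na2S2O3 work-up
Reagents that add atoms: bromine, BrBr
Why: Electrophilic aromatic bromination of a phenol, in which the free hydroxyl at C1 is the strongest activator in the molecule and both its ortho positions are occupied (C2 O-aryl, C6 Br), so one equivalent of Br2 should enter para to it at C4 in preference to C5 or to ring B, which is activated only by the shared, electron-depleted ether oxygen.

**Compound list**
1 | 1,2-dimethoxybenzene (veratrole) | COc1ccccc1OC | starting material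
2 | 3,6-dilithio-1,2-dimethoxybenzene (TMEDA-solvated) | COc1c([Li])ccc([Li])c1OC | intermediate (not isolated)
3 | 1,4-dibromo-2,3-dimethoxybenzene | COc1c(Br)ccc(Br)c1OC | intermediate
4 | 2,4,7-tribromo-1,3,2-benzodioxaborole | BrB1Oc2c(Br)ccc(Br)c2O1 | intermediate (not isolated)
5 | 3,6-dibromobenzene-1,2-diol | Oc1c(Br)ccc(Br)c1O | intermediate
6 | 1-bromo-2-iodobenzene | Brc1ccccc1I | starting material
7 | 1,3,5-trimethoxybenzene | COc1cc(OC)cc(OC)c1 | starting material
8 | 1-bromo-2-[hydroxy(tosyloxy)iodo]benzene | Cc1ccc(cc1)S(=O)(=O)OI(O)c1ccccc1Br | intermediate (not isolated)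
9 | (2-bromophenyl)(2,4,6-trimethoxyphenyl)iodonium 4-methylbenzenesulfonate | COc1cc(OC)c([I+]c2ccccc2Br)c(OC)c1.Cc1ccc(cc1)S(=O)(=O)[O-] | intermediate
10 | 3,6-dibromo-2-(2-bromophenoxy)phenol | Oc1c(Br)ccc(Br)c1Oc1ccccc1Br | intermediate
11 | 3,4,6-tribromo-2-(2-bromophenoxy)phenol | Oc1c(Br)cc(Br)c(Br)c1Oc1ccccc1Br | target

**Step count**
Total: 5 steps. Longest linear sequence: 4 steps (steps 1, 2, 4 and 5 from veratrole); step 3 is a one-step side branch.

**Steps most likely to fail**

Step 4. The catecholate may be arylated twice or oxidised by the trivalent iodine reagent, so that little mono-ether is obtained. The fallback replaces statistical control by a protecting group and sets out from 3. One methyl ether would be cleaved with NaSEt (DMF, 110 °C); the phenoxide formed shuts down the second cleavage, and either methyl gives the same product, 3,6-dibromo-2-methoxyphenol F1. F1 has a single hydroxyl and would be arylated with 9 (K2CO3, MeCN, 50 °C) to 1,4-dibromo-2-(2-bromophenoxy)-3-methoxybenzene F2. BBr3 (CH2Cl2, –78 °C → rt) would then remove the remaining methyl group, and the route is rejoined at 10.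

Step 1. The second lithiation may stay incomplete, and during the quench lithium–bromine exchange between aryllithium and aryl bromide may scramble the product into mono-, di- and unbrominated material. The fallback sets out from 1 and moves C–Br formation from the anionic quench to an electrophilic ipso-substitution. The dilithio species 2 would be quenched with Me3SiCl to give 1,2-dimethoxy-3,6-bis(trimethylsilyl)benzene F3, a stable compound that can be freed from mono-silylated material by distillation or crystallisation. Ipso-bromodesilylation with Br2 (CH2Cl2, 0 °C) would then place bromine at exactly the two silylated carbons, and the route is rejoined at 3.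

Step 5. Bromination may lose site- and ring-selectivity, with attack para to the ether oxygen on ring B or a second bromination competing with attack at C4. The fallback sets out from 10 and uses an electrophile that reacts only with free phenols. Nitrosation (NaNO2, AcOH/H2O, 0 °C) should occur solely para to the hydroxyl and give 3,6-dibromo-2-(2-bromophenoxy)-4-nitrosophenol F4. Reduction with Na2S2O4 (aq EtOH) would give 4-amino-3,6-dibromo-2-(2-bromophenoxy)phenol F5. Diazotisation (NaNO2, aq HBr, 0 °C) would give 2,5-dibromo-3-(2-bromophenoxy)-4-hydroxybenzenediazonium bromide F6, and a Sandmeyer reaction with CuBr (aq HBr, 60 °C) would install the bromine at C4, rejoining the route at 11.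

**Further compounds**
F1 | step 4 | 3,6-dibromo-2-methoxyphenol | COc1c(Br)ccc(Br)c1O
F2 | step 4 | 1,4-dibromo-2-(2-bromophenoxy)-3-methoxybenzene | COc1c(Br)ccc(Br)c1Oc1ccccc1Br
F3 | step 1 | 1,2-dimethoxy-3,6-bis(trimethylsilyl)benzene | COc1c([Si](C)(C)C)ccc([Si](C)(C)C)c1OC
F4 | step 5 | 3,6-dibromo-2-(2-bromophenoxy)-4-nitrosophenol | Oc1c(Br)cc(N=O)c(Br)c1Oc1ccccc1Br
F5 | step 5 | 4-amino-3,6-dibromo-2-(2-bromophenoxy)phenol | Nc1cc(Br)c(O)c(Oc2ccccc2Br)c1Br
F6 | step 5 | 2,5-dibromo-3-(2-bromophenoxy)-4-hydroxybenzenediazonium bromide | Oc1c(Br)cc([N+]#N)c(Br)c1Oc1ccccc1Br.[Br-]
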